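**Retrosynthetic overview**
1. Target 8 ⇐ 6 by one acidic deprotection: the catechol ketal, the 3,4-acetonide and the 1,5-lactone are hydrolysed, while the tertiary cinnamate on C1 stays.
2. 6 ⇐ acrylate 4 + arene 5 by cutting the bond between the alkene carbon beta to the ester carbonyl and the aryl carbon: a twofold C–H (dehydrogenative Heck) coupling in which neither partner carries a halogen or metal handle.
3. 4 ⇐ quinide acetonide 2 + acryloyl chloride 3; 2 ⇐ (−)-quinic acid 1, which supplies the cyclohexane ring and all four stereocentres.
4. Ring order: cyclohexane bought with 1; lactone and dioxolane rings closed together in step 1 as temporary rings; benzodioxole ring brought in intact with 5 in step 3; the three temporary rings opened in step 4. The key step closes no ring.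
5. Enabling feature: the C5–H bond of the 1,3-benzodioxole ring of 5 (para to ring oxygen O1, unflanked, equivalent to C6–H through the mirror plane containing C2) as the nucleophilic partner, and the unsubstituted terminal =CH2 of the acrylate on O1 of the quinide as the acceptor.

Key step: step 3

Remark: the configuration in the target SMILES is that of natural (−)-quinic acid (O1, O3 and O4 on one face of the ring, O5 and the carboxyl group on the other; 3R,5R). All ring stereocentres are therefore taken from the chiral pool and none is created. Quinic acid numbering (C1 = carbinol carbon bearing CO2H) is used throughout.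

**Step 1**
Reactants: 1 (−)-quinic acid
Product: 2 3,4-O-isopropylidene-1,5-quinide (1,5-lactone of quinic acid, carboxyl on C1 closed onto O5; cis-3,4-diol as acetonide; tertiary 1-OH free; stereocentres as in 1)
Conditions: 2,2-dimethoxypropane, TsOH·H2O (cat.), acetone, reflux
Reagents that add atoms: 2,2-dimethoxypropane, COC(C)(C)OC
Why: Acid-catalysed transketalisation should protect the only cis-vicinal diol (3-OH/4-OH) as the five-membered acetonide while the carboxyl group, cis to 5-OH, closes the bicyclic lactone (Fischer-type lactonisation) under the same dehydrating conditions, leaving the tertiary 1-OH as the only free hydroxyl; no stereocentre is formed or touched.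

**Step 2**
Reactants: 2 3,4-O-isopropylidene-1,5-quinide; 3 acryloyl chloride
Product: 4 1-O-acryloyl-3,4-O-isopropylidene-1,5-quinide
Conditions: iPr2NEt, DMAP (cat.), BHT (trace), CH2Cl2, 0 °C to rt
Reagents that add atoms: none
Why: DMAP-catalysed O-acylation (nucleophilic catalysis through the N-acryloylpyridinium ion) of the sole free hydroxyl group should give the tertiary acrylate; the C1–O bond is not broken, so the C1 configuration is retained.

**Step 3**
Reactants: 4 1-O-acryloyl-3,4-O-isopropylidene-1,5-quinide; 5 2,2-dimethyl-1,3-benzodioxole (catechol acetonide, 4 equiv)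
Product: 6 1-O-[(E)-3-(2,2-dimethyl-1,3-benzodioxol-5-yl)prop-2-enoyl]-3,4-O-isopropylidene-1,5-quinide
Conditions: Pd(OAc)2 (10 mol %), 3-methyl-2-(phenylthio)butanoic acid (10 mol %), PhCO3tBu (1.5 equiv), AcOH, 80 °C
Reagents that add atoms: none
Why: The Pd(OAc)2 carrying the thioether–carboxylate ligand should metalate the C5–H bond of 5 (electrophilic concerted metalation–deprotonation para to O1), the aryl–palladium species adds syn across the acrylate C=C of 4 with the aryl group going to the terminal carbon, syn beta-hydride elimination releases the cinnamate 6, and the zerovalent palladium formed is reoxidised to divalent palladium by tert-butyl perbenzoate. The closest known reaction type is the non-directed Fujiwara–Moritani (dehydrogenative Heck) olefination of alkoxyarenes with acrylates under Pd(OAc)2 catalysis with sulfur–oxygen or pyridine-type ligands. No ring is closed and no stereocentre is formed; the only stereochemical element created is the E double bond, fixed by the syn-insertion/syn-elimination sequence and by the thermodynamic preference of the cinnamate. The step needs site selectivity on the arene (C5 against C4), which the substrate secures because 5 has only two kinds of C–H bond, C5–H and C6–H are equivalent, and C5 is para to a ring oxygen and unflanked whereas C4 is only ortho-activated and lies next to the ring fusion. Double olefination should be held back by the excess of 5 and by the lower nucleophilicity of the cinnamate product, and 4 offers neither a free hydroxyl group nor another C–H bond prone to palladation. In one operation the step should form the aryl–vinyl bond, fix the 1,2,4-substitution pattern of the catechol ring and set the alkene geometry.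

**Step 4**
Reactants: 6 1-O-[(E)-3-(2,2-dimethyl-1,3-benzodioxol-5-yl)prop-2-enoyl]-3,4-O-isopropylidene-1,5-quinide
Product: 8 1-O-caffeoylquinic acid, via 1-O-caffeoyl-1,5-quinide 7 (not isolated)
Conditions: TFA/H2O (9:1), 0 °C to rt; then evaporate, 1 M aq HCl/THF (1:1), rt, argon, dark
Reagents that add atoms: water, O
Why: Acid-catalysed ketal hydrolysis should cleave both isopropylidene groups to give 7, and dilute aqueous acid should then open the strained bicyclic lactone by acyl–oxygen hydrolysis, while the tertiary cinnamate on C1 resists ionisation (the cation would sit alpha to a carbonyl group) and acyl substitution (hindered, conjugated); only bonds to ketal and acyl carbons are broken, so C1, C3, C4 and C5 keep their configuration.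

**Compound list**
1 | (−)-quinic acid, (1S,3R,4S,5R)-1,3,4,5-tetrahydroxycyclohexane-1-carboxylic acid | O[C@]1(C(=O)O)C[C@@H](O)[C@H](O)[C@H](O)C1 | starting material
2 | 3,4-O-isopropylidene-1,5-quinide (quinic acid 1,5-lactone 3,4-acetonide, free tertiary 1-OH) | O[C@]1(C(=O)O2)C[C@@H]2[C@@H]3OC(C)(C)O[C@@H]3C1 | intermediate
3 | acryloyl chloride | C=CC(=O)Cl | starting material
4 | 1-O-acryloyl-3,4-O-isopropylidene-1,5-quinide | C=CC(=O)O[C@]1(C(=O)O2)C[C@@H]2[C@@H]3OC(C)(C)O[C@@H]3C1 | intermediate
5 | 2,2-dimethyl-1,3-benzodioxole | CC1(C)Oc2ccccc2O1 | starting material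
6 | 1-O-[(E)-3-(2,2-dimethyl-1,3-benzodioxol-5-yl)prop-2-enoyl]-3,4-O-isopropylidene-1,5-quinide | CC1(C)Oc2ccc(/C=C/C(=O)O[C@]3(C(=O)O4)C[C@@H]4[C@@H]5OC(C)(C)O[C@@H]5C3)cc2O1 | intermediate
7 | 1-O-caffeoyl-1,5-quinide (1-O-[(E)-3-(3,4-dihydroxyphenyl)prop-2-enoyl]quinic acid 1,5-lactone) | O=C(/C=C/c1ccc(O)c(O)c1)O[C@]1(C(=O)O2)C[C@@H]2[C@H](O)[C@H](O)C1 | intermediate
8 | 1-O-caffeoylquinic acid (1-O-[(E)-3-(3,4-dihydroxyphenyl)prop-2-enoyl] ester of (−)-quinic acid) | O=C(/C=C/c1ccc(O)c(O)c1)O[C@]1(C(=O)O)C[C@@H](O)[C@H](O)[C@H](O)C1 | target

**Summary**
Total step count: 4. Longest linear sequence: 4 steps (1 → 2 → 4 → 6 → 8).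

Steps most likely to fail:

Step 3: palladation of the arene may be insufficiently site-selective (C4 against C5), or the catalyst may deactivate before the hindered acrylate is consumed. The fallback sets out from 5 and pre-functionalises the arene. Electrophilic bromination of 5 with N-bromosuccinimide in MeCN at 0 °C should give 5-bromo-2,2-dimethyl-1,3-benzodioxole F1, with bromine para to oxygen. A Mizoroki–Heck reaction of F1 with 4 (Pd(OAc)2, P(o-tol)3, Et3N, DMF, 90 °C) should then come back to the route at 6.

Step 2: acylation of the hindered tertiary hydroxyl group may be slow enough for polymerisation or amine conjugate addition of the acryloyl unit to compete. The fallback sets out from 2 and uses a masked acrylate. Acylation with 3-chloropropanoyl chloride (pyridine, DMAP, CH2Cl2, rt, heating if needed) should give 1-O-(3-chloropropanoyl)-3,4-O-isopropylidene-1,5-quinide F2. Elimination of HCl with Et3N in CH2Cl2 at rt should then come back to the route at 4.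

Step 4: lactone opening may be incomplete, or the cinnamate may be slowly hydrolysed or migrate during long exposure to acid. The fallback sets out from 6 and opens the lactone under basic conditions while the catechol is still masked. LiOH (1.1 equiv) in THF/H2O at 0 °C, followed by acidification to pH 3 with dilute HCl, should give 1-O-[(E)-3-(2,2-dimethyl-1,3-benzodioxol-5-yl)prop-2-enoyl]-3,4-O-isopropylidenequinic acid F3. A short treatment with TFA/H2O (3:1) at rt should remove both ketals and come back to the route at 8.

**Further compounds**
F1 | step 3 | 5-bromo-2,2-dimethyl-1,3-benzodioxole | CC1(C)Oc2ccc(Br)cc2O1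
F2 | step 2 | 1-O-(3-chloropropanoyl)-3,4-O-isopropylidene-1,5-quinide | O=C(CCCl)O[C@]1(C(=O)O2)C[C@@H]2[C@@H]3OC(C)(C)O[C@@H]3C1
F3 | step 4 | 1-O-[(E)-3-(2,2-dimethyl-1,3-benzodioxol-5-yl)prop-2-enoyl]-3,4-O-isopropylidenequinic acid | CC1(C)Oc2ccc(/C=C/C(=O)O[C@]3(C(=O)O)C[C@@H](O)[C@@H]4OC(C)(C)O[C@@H]4C3)cc2O1
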